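## Analysis of the target

The target is a flavone: a benzo ring A fused to a 4-pyranone ring C (O1, C2, C3, C4, C4a, C8a), with ring B attached at C2. Every core carbon is sp2, so the target has no stereocentre; any stereocentre made on the way must be removable. Four of the six oxygens are methyl ethers (C3, C7, C2', C4') and two are free phenols (C6, C5'). Each phenol sits next to a methyl ether, so the two hydroxyls cannot be freed by a late selective demethylation and have to be carried as a different ether from the start. Both phenols are para to another oxygen (6-OH to O1, 5'-OH to the 2'-methoxy group), which makes the free compound oxidation-prone in base and air, and the open positions C8, C3' and C6' invite electrophilic halogenation. The main difficulties are the 3-methoxy enol ether, which excludes ynone and propiolate routes, and ring A, which has hydrogen at both C5 and C8 and no 5-hydroxyl to steer an acylation. The strategy rests on one feature: O1 on C8a and the acyl carbon C4 on C4a are ortho neighbours on ring A, which is the pattern of an aryne 1,2-difunctionalisation. The adjacent C5 carries only hydrogen, so it can hold a temporary chlorine that polarises the aryne and later leaves in the same hydrogenolysis that frees the two phenols.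

## Retrosynthetic reasoning

**21 back to 19.** The target 21 is traced to flavone 19, its 6,5'-dibenzyl ether with an extra chlorine on C5. Two O–benzyl bonds and the C5–Cl bond are cut, so the final operation is only reductive cleavage, passing through the chloro diphenol 20. The oxidation-prone free phenols then appear only at the very end.

**19 back to 18.** The C2=C3 double bond of 19 is removed to give the trans chromanone 18. This puts the unsaturation in a separate oxidation step, so ring C can be closed at the saturated level by a reversible conjugate addition. Both stereocentres of 18 are erased here, and any ring-opened chalcone (the protonated form of 17) converges on the same flavone.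

**18 back to 8 and 15 (key disconnection).** Three bonds are cut: O1–C8a, C4–C4a and O1–C2. This releases ring A as the aryne 16, made from silyl triflate 8, and the rest of ring C as acid 15. The acid carries C2, C3 with its methoxy group, C4 and the oxygen that becomes O1. The cut is made here because the ortho O/acyl pair on ring A is exactly what an aryne takes up from a carboxylic acid, and because the acid delivers O1 so that no protecting group is needed on it. The forward reaction has to add the carboxylate oxygen at C8a and not at C4a. The chlorine on C5, next to the aryne, is there to secure this, and it is the reason the chlorine is carried.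

**8 back to 1.** The silyl triflate 8 is traced to bromophenol 5 through an O-silylation, bromine–lithium exchange, retro-Brook shift and triflation sequence (via 6 and 7). Bromophenol 5 comes from phenol 4 by bromination at its only free ortho position. Phenol 4 comes from aldehyde 2 by Baeyer–Villiger excision of the formyl carbon (via formate 3), and 2 from the purchasable chlorophenol aldehyde 1 by benzylation. In 1 the chlorine already lies between the formyl carbon and the hydroxyl, so after these steps it ends up on C5, flanked by C4a and C6, with no separate halogenation step.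

**15 back to 12 and 13.** The C2=C3 bond of the acrylic acid 15 (flavone numbering) is cut by a Claisen-type condensation between aldehyde 12 and methyl methoxyacetate 13, followed by saponification of ester 14. The two-carbon ester brings C3, the 3-methoxy group and C4 in one piece, so the enol ether oxygen never has to be introduced on the heterocycle.

**12 back to 9.** Aldehyde 12 is traced through formylation (via iminium salt 11) to benzyl ether 10 and on to 2,4-dimethoxyphenol 9. The formyl group enters para to one methoxy group and ortho to the other, which is the substitution pattern ring B needs.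

## Alternatives that were turned down

Alternative 1: Ring C is opened at C4a–C4 and C4–C3, with carbon monoxide as C4. In the forward sense the ring A iodide 1,4-bis(benzyloxy)-2-iodo-5-methoxybenzene A2, CO and the enolate of the ring B ketone 1-[5-(benzyloxy)-2,4-dimethoxyphenyl]-2-methoxyethan-1-one A3 would be joined under Pd(dba)2 and Xantphos to the 1,3-diketone A1. Global debenzylation and acid cyclodehydration would then close O1–C2.
- For: three simple components combine convergently, and the iodine fixes the ring A regiochemistry with no selectivity question and no auxiliary chlorine. On that point it is stronger than the aryne route.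
- Against: no ring closes in the key step. O1 has to be carried as a third benzyl ether ortho to the iodide, which crowds the acyl-palladium on an already electron-rich ring. The α-methoxy enolate is hindered, so direct non-carbonylative α-arylation can compete when CO insertion lags. A1 is more acidic than A3, so it consumes base and is open to a second acylation or retro-Claisen cleavage.
- Comparison: the step count would be about the same, with two operations still needed after the coupling. The chosen route forms three bonds and ring C in one operation and needs no protecting group on O1.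

Alternative 2: Ring A is opened at C6–C7 and built last on a finished pyranone. Photolysis of the diazoketone 2-[5-(benzyloxy)-2,4-dimethoxyphenyl]-5-(2-diazoacetyl)-3-methoxy-6-[(E)-2-methoxyvinyl]-4H-pyran-4-one A5 would trigger a Wolff rearrangement to a ketene at C5=C6. A 6π electrocyclisation onto the enol ether carbon C7 and enolisation would then give the phenol A4.
- For: the ketene oxygen becomes the free 6-hydroxyl next to a 7-methoxy group that is already in place. Ring A then needs no benzyl group, no chlorine and no regiocontrol, so it is stronger than the chosen route at differentiating the ring A oxygens.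
- Against: A5 is a 4-pyranone with four different substituents, and assembling it would take more steps than the whole chosen route. The pyranone is itself a photoactive chromophore, the electron-rich enol ether can add to the ketene in a [2+2] sense, and the C4a=C8a bond of a vinylogous ester is a poor diene component.
- Comparison: the chosen route takes ring A from a purchasable benzaldehyde in four steps and puts its one uncertain step on fragments that are cheap to remake.

Alternative 3: Only O1–C8a is cut. The enol oxygen of the ring B carbonyl in the diketone 1-[5-(benzyloxy)-2-bromo-4-methoxyphenyl]-3-[5-(benzyloxy)-2,4-dimethoxyphenyl]-2-methoxypropane-1,3-dione A7 would displace bromide under CuI, 1,10-phenanthroline and Cs2CO3 and give the dibenzyl flavone A6 directly.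
- For: the flavone oxidation level is reached without a dehydrogenation, there is no chlorine to remove, and the bromine fixes the regiochemistry. As a single step it is more predictable than the aryne insertion.
- Against: the step forms one bond, and the burden moves to A7. Making A7 needs C-acylation of an α-methoxy ketone enolate by a hindered 2-bromoaroyl donor, with O-acylation as a competitor. The α-methoxy group lowers the enol content that the cyclisation depends on, and the C–Br bond lies on an electron-rich ring.
- Comparison: overall it is longer. The chosen route merges acylation, O-arylation and ring closure into one step from an acid and an aryne, at the price of a regiochemical question that the chlorine is placed to answer.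

Key step: step 8

Remark: compounds 1, 9 and 13 are taken as purchasable, racemic compounds are drawn as one enantiomer, and the iminium salt 11 is written as its chloride.

## Route

Step 1
Reactants: 1 2-chloro-3-hydroxy-4-methoxybenzaldehyde
Product: 2 3-(benzyloxy)-2-chloro-4-methoxybenzaldehyde
Conditions: BnBr, K2CO3, DMF, 60 °C
Reagents that add atoms: benzyl bromide, BrCc1ccccc1
Why: Williamson ether synthesis; the phenol flanked by chlorine and methoxy is acidic enough for carbonate, and the aldehyde is inert under these conditions.

Step 2
Reactants: 2 3-(benzyloxy)-2-chloro-4-methoxybenzaldehyde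
Product: 4 3-(benzyloxy)-2-chloro-4-methoxyphenol, via aryl formate 3 (not isolated)
Conditions: mCPBA, CH2Cl2, 0 °C → rt; then K2CO3 (cat.), MeOH, rt
Reagents that add atoms: 3-chloroperoxybenzoic acid (mCPBA), OOC(=O)c1cccc(Cl)c1
Why: Baeyer–Villiger oxidation; the para-methoxy group makes the aryl group migrate in preference to hydrogen, so the formate 3 forms and mild methanolysis frees the phenol. The benzyl ether and the chlorine are untouched.

Step 3
Reactants: 4 3-(benzyloxy)-2-chloro-4-methoxyphenol
Product: 5 3-(benzyloxy)-6-bromo-2-chloro-4-methoxyphenol
Conditions: NBS, MeCN, −20 → 0 °C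
Reagents that add atoms: N-bromosuccinimide, O=C1CCC(=O)N1Br
Why: Electrophilic aromatic bromination; C6 is the only free position ortho to the hydroxyl and is also para to the benzyloxy group, whereas C5 is activated only by the adjacent methoxy group. Cold aprotic conditions keep oxidation of the electron-rich phenol in check.

Step 4
Reactants: 5 3-(benzyloxy)-6-bromo-2-chloro-4-methoxyphenol
Product: 8 3-(benzyloxy)-2-chloro-4-methoxy-6-(trimethylsilyl)phenyl trifluoromethanesulfonate, via aryl trimethylsilyl ether 6 (not isolated), via lithium 2-silylphenoxide 7 (not isolated)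
Conditions: HMDS, THF, 65 °C, then evaporation; n-BuLi, THF, −100 °C; Tf2O, −100 °C → rt
Reagents that add atoms: hexamethyldisilazane, C[Si](C)(C)N[Si](C)(C)C; trifluoromethanesulfonic anhydride, O=S(=O)(OS(=O)(=O)C(F)(F)F)C(F)(F)F
Why: Standard sequence to o-silylaryl triflates: O-silylation, bromine–lithium exchange, 1,3-retro-Brook shift of silicon from oxygen to carbon, then triflation of the phenoxide. At −100 °C the exchange is far faster than attack on the C–Cl bond or benzylic deprotonation.

Step 5
Reactants: 9 2,4-dimethoxyphenol
Product: 10 1-(benzyloxy)-2,4-dimethoxybenzene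
Conditions: BnBr, K2CO3, acetone, reflux
Reagents that add atoms: benzyl bromide, BrCc1ccccc1
Why: Williamson ether synthesis; protecting the phenol first also prevents O-formylation in the next step.

Step 6
Reactants: 10 1-(benzyloxy)-2,4-dimethoxybenzene
Product: 12 5-(benzyloxy)-2,4-dimethoxybenzaldehyde, via aryl iminium salt 11 (not isolated)
Conditions: POCl3, DMF, 0 → 60 °C; then ice-water
Reagents that add atoms: N,N-dimethylformamide, CN(C)C=O; water, O
Why: Vilsmeier–Haack formylation; the position para to one methoxy group and ortho to the other is the most activated and least hindered site, as in the formylation of 1,2,4-trimethoxybenzene. The site between the two methoxy groups is crowded and the site ortho to the benzyloxy group has only one activating oxygen.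

Step 7
Reactants: 12 5-(benzyloxy)-2,4-dimethoxybenzaldehyde; 13 methyl methoxyacetate
Product: 15 (Z)-3-[5-(benzyloxy)-2,4-dimethoxyphenyl]-2-methoxyacrylic acid, via methyl ester 14 (not isolated)
Conditions: 13 (4 equiv), NaOMe, MeOH, 65 °C; then aq. NaOH, 65 °C; HCl to pH 2
Reagents that add atoms: sodium hydroxide, [Na+].[OH-]
Why: Claisen-type aldol condensation of the ester enolate with the aldehyde, then E1cB loss of water, should give the more stable Z ester with the aryl group trans to the carboxyl. Saponification in the same flask gives the acid, which can be purified by crystallisation.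

Step 8
Reactants: 8 3-(benzyloxy)-2-chloro-4-methoxy-6-(trimethylsilyl)phenyl trifluoromethanesulfonate; 15 (Z)-3-[5-(benzyloxy)-2,4-dimethoxyphenyl]-2-methoxyacrylic acid
Product: 18 (±)-trans-6-(benzyloxy)-2-[5-(benzyloxy)-2,4-dimethoxyphenyl]-5-chloro-3,7-dimethoxychroman-4-one, via aryne 16 (not isolated), via chalcone phenoxide 17 (not isolated)
Conditions: 8 (1.3 equiv), CsF (4 equiv), THF, 125 °C, sealed tube
Reagents that add atoms: none
Why: Fluoride strips the silyl group of 8 and triflate leaves to give aryne 16; the carboxylate of 15 adds through oxygen to the aryne carbon remote from chlorine (the future C8a), because the chlorine on the adjacent ring carbon distorts the triple bond toward attack at the distal carbon and stabilises the negative charge developing at C4a, while the two more remote alkoxy groups pull in opposite directions and largely cancel. The C4a anion then attacks the carbonyl of the aryl ester just formed through a four-membered transition state, and opening of the resulting benzoxetene alkoxide leaves the acyl carbon C4 on C4a and phenoxide 17 on C8a, a net insertion of the aryne into the C–O bond of the acid. The closest known reaction type is the CsF-mediated insertion of arynes into carboxylic acids to give o-hydroxyaryl ketones, which with cinnamic acids runs on to 2-arylchroman-4-ones. Ring C closes by 6-endo-trig oxa-Michael addition of the phenoxide oxygen of 17 to C2 of the α-methoxy enone; the chlorine ortho to the ketone twists the carbonyl out of the plane of ring A, which destabilises the open chalcone and offsets the poor electrophilicity of the donor-substituted β-carbon. The two new stereocentres C2 and C3 are under thermodynamic control: reversible ring opening and enolisation at C3 let the racemate settle in the 2,3-trans arrangement with both substituents equatorial, and both centres are removed in step 9 in any case. Three selectivities are needed: the site of carboxylate addition (secured by the chlorine), acyl transfer ahead of protonation of the aryl anion (secured by the hot aprotic medium in which the acid is present only as its caesium salt), and attack at the ester carbonyl in preference to the β-carbon or to loss of chloride (secured by the proximity of the carbonyl and the deactivated alkene).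

Step 9
Reactants: 18 (±)-trans-6-(benzyloxy)-2-[5-(benzyloxy)-2,4-dimethoxyphenyl]-5-chloro-3,7-dimethoxychroman-4-one
Product: 19 6-(benzyloxy)-2-[5-(benzyloxy)-2,4-dimethoxyphenyl]-5-chloro-3,7-dimethoxy-4H-chromen-4-one
Conditions: I2 (0.2 equiv), DMSO, 130 °C
Reagents that add atoms: none
Why: Iodine/DMSO dehydrogenation of a flavanone: the C3 enol is iodinated, HI is lost across C2–C3, and DMSO reoxidises HI to iodine. Any ring-opened hydroxychalcone carried over from step 8 cyclises and is oxidised to the same flavone, and any adventitious ring iodination would be reduced off in step 10.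

Step 10
Reactants: 19 6-(benzyloxy)-2-[5-(benzyloxy)-2,4-dimethoxyphenyl]-5-chloro-3,7-dimethoxy-4H-chromen-4-one
Product: 21 6-hydroxy-2-(5-hydroxy-2,4-dimethoxyphenyl)-3,7-dimethoxy-4H-chromen-4-one (6,5'-dihydroxy-3,7,2',4'-tetramethoxyflavone), via chloro diphenol 20 (not isolated)
Conditions: H2 (1 atm), 10% Pd/C, THF–MeOH, rt; then Et3N, H2, rt → 40 °C
Reagents that add atoms: none
Why: Catalytic hydrogenolysis: the two aryl benzyl ethers are cleaved first in neutral medium, because amines can retard O-debenzylation. Triethylamine is then added to take up HCl and drive Pd/C hydrodechlorination of the C5–Cl bond. The tetrasubstituted, conjugated C2=C3 bond of the flavone is not expected to be reduced at one atmosphere.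

## Compound list

1 | 2-chloro-3-hydroxy-4-methoxybenzaldehyde | COc1ccc(C=O)c(Cl)c1O | starting material
2 | 3-(benzyloxy)-2-chloro-4-methoxybenzaldehyde | COc1ccc(C=O)c(Cl)c1OCc1ccccc1 | intermediate
3 | 3-(benzyloxy)-2-chloro-4-methoxyphenyl formate | COc1ccc(OC=O)c(Cl)c1OCc1ccccc1 | intermediate
4 | 3-(benzyloxy)-2-chloro-4-methoxyphenol | COc1ccc(O)c(Cl)c1OCc1ccccc1 | intermediate
5 | 3-(benzyloxy)-6-bromo-2-chloro-4-methoxyphenol | COc1cc(Br)c(O)c(Cl)c1OCc1ccccc1 | intermediate
6 | [3-(benzyloxy)-6-bromo-2-chloro-4-methoxyphenoxy]trimethylsilane | COc1cc(Br)c(O[Si](C)(C)C)c(Cl)c1OCc1ccccc1 | intermediate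
7 | lithium 3-(benzyloxy)-2-chloro-4-methoxy-6-(trimethylsilyl)phenoxide | COc1cc([Si](C)(C)C)c([O-])c(Cl)c1OCc1ccccc1.[Li+] | intermediate
8 | 3-(benzyloxy)-2-chloro-4-methoxy-6-(trimethylsilyl)phenyl trifluoromethanesulfonate | COc1cc([Si](C)(C)C)c(OS(=O)(=O)C(F)(F)F)c(Cl)c1OCc1ccccc1 | intermediate
9 | 2,4-dimethoxyphenol | COc1ccc(O)c(OC)c1 | starting material
10 | 1-(benzyloxy)-2,4-dimethoxybenzene | COc1ccc(OCc2ccccc2)c(OC)c1 | intermediate
11 | [5-(benzyloxy)-2,4-dimethoxyphenyl]methylidene-dimethylammonium chloride | COc1cc(OC)c(OCc2ccccc2)cc1C=[N+](C)C.[Cl-] | intermediate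
12 | 5-(benzyloxy)-2,4-dimethoxybenzaldehyde | COc1cc(OC)c(OCc2ccccc2)cc1C=O | intermediate
13 | methyl methoxyacetate | COCC(=O)OC | starting material
14 | methyl (Z)-3-[5-(benzyloxy)-2,4-dimethoxyphenyl]-2-methoxyacrylate | CO/C(C(=O)OC)=C\c1cc(OCc2ccccc2)c(OC)cc1OC | intermediate
15 | (Z)-3-[5-(benzyloxy)-2,4-dimethoxyphenyl]-2-methoxyacrylic acid | CO/C(C(=O)O)=C\c1cc(OCc2ccccc2)c(OC)cc1OC | intermediate
16 | 4-(benzyloxy)-3-chloro-5-methoxybenzyne (1,2-didehydrobenzene) | COC1=CC#CC(Cl)=C1OCc1ccccc1 | intermediate
17 | caesium 4-(benzyloxy)-2-[(Z)-3-[5-(benzyloxy)-2,4-dimethoxyphenyl]-2-methoxyacryloyl]-3-chloro-5-methoxyphenoxide | CO/C(=C\c1cc(OCc2ccccc2)c(OC)cc1OC)C(=O)c1c([O-])cc(OC)c(OCc2ccccc2)c1Cl.[Cs+] | intermediate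
18 | (±)-trans-6-(benzyloxy)-2-[5-(benzyloxy)-2,4-dimethoxyphenyl]-5-chloro-3,7-dimethoxychroman-4-one (2R,3R enantiomer drawn) | COc1cc(OC)c(OCc2ccccc2)cc1[C@@H]1[C@H](C(=O)c2c(Cl)c(OCc3ccccc3)c(OC)cc2O1)OC | intermediate
19 | 6-(benzyloxy)-2-[5-(benzyloxy)-2,4-dimethoxyphenyl]-5-chloro-3,7-dimethoxy-4H-chromen-4-one | COc1cc(OC)c(OCc2ccccc2)cc1-c1oc2cc(OC)c(OCc3ccccc3)c(Cl)c2c(=O)c1OC | intermediate
20 | 5-chloro-6-hydroxy-2-(5-hydroxy-2,4-dimethoxyphenyl)-3,7-dimethoxy-4H-chromen-4-one | COc1cc(OC)c(-c2oc3cc(OC)c(O)c(Cl)c3c(=O)c2OC)cc1O | intermediate
21 | 6-hydroxy-2-(5-hydroxy-2,4-dimethoxyphenyl)-3,7-dimethoxy-4H-chromen-4-one (6,5'-dihydroxy-3,7,2',4'-tetramethoxyflavone) | COc1cc(OC)c(-c2oc3cc(OC)c(O)cc3c(=O)c2OC)cc1O | target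

## Step count and least certain steps

Total step count: 10. Longest linear sequence: 7 steps (steps 1–4, 8, 9, 10); the ring B branch (steps 5–7) joins at step 8.

**Step 8 (key step).** Several things can go wrong here.
- The aryl anion may be protonated before the acyl shift, which stops the sequence at the aryl ester.
- Regiocontrol of the carboxylate addition may be incomplete, because the 7-methoxy group works weakly against the chlorine.
- The o-chloroaryl anion may lose chloride and open a second aryne.
- Excess aryne may arylate the phenoxide or the enolate, the more so because the donor-substituted enone closes slowly.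

The fallback creates the same o-metallated aryl ester by halogen–metal exchange instead of by aryne addition. It sets out from acid 15 and returns to the route at target 21.
- Purchasable 4-(benzyloxy)-3-methoxyphenol F1 is iodinated with NIS at the position ortho to the hydroxyl and para to the methoxy group, giving 4-(benzyloxy)-2-iodo-5-methoxyphenol F2.
- Esterification of F2 with 15 (EDC·HCl, DMAP, CH2Cl2) gives the aryl ester 4-(benzyloxy)-2-iodo-5-methoxyphenyl (Z)-3-[5-(benzyloxy)-2,4-dimethoxyphenyl]-2-methoxyacrylate F3.
- n-BuLi in THF at −100 °C effects iodine–lithium exchange. The same O-to-C acyl shift (an exchange-initiated anionic Fries rearrangement) and, on warming, oxa-Michael closure should give the chlorine-free chromanone (±)-trans-6-(benzyloxy)-2-[5-(benzyloxy)-2,4-dimethoxyphenyl]-3,7-dimethoxychroman-4-one F4.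
- Iodine in DMSO, as in step 9, gives 6-(benzyloxy)-2-[5-(benzyloxy)-2,4-dimethoxyphenyl]-3,7-dimethoxy-4H-chromen-4-one F5, and neutral hydrogenolysis over Pd/C gives 21.

**Step 10.** The C5–Cl bond may be reduced incompletely, since it is crowded between the carbonyl and the C6 oxygen and, once the phenol is free and base is present, sits on a phenoxide-rich ring. The pyranone double bond could also be slowly over-reduced if the reaction is forced. The fallback separates the two reductions. It sets out from 19 and returns at 21. Homogeneous transfer hydrodechlorination (Pd(OAc)2, XPhos, HCO2Na, DMF, 100 °C) on the fully benzylated compound gives 6-(benzyloxy)-2-[5-(benzyloxy)-2,4-dimethoxyphenyl]-3,7-dimethoxy-4H-chromen-4-one F6, the same structure as F5. Plain hydrogenolysis (H2, Pd/C, THF–MeOH, no base) then gives 21.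

**Step 9.** Iodination at the tertiary, methoxy-bearing C3 may be slow. Over a long reaction at 130 °C, HI could cleave ethers or iodine could substitute the electron-rich rings. The fallback replaces halogenation–elimination by hydride abstraction. It sets out from 18 and returns at 19. TBSOTf and Et3N in CH2Cl2 give the silyl enol ether (±)-{[6-(benzyloxy)-2-[5-(benzyloxy)-2,4-dimethoxyphenyl]-5-chloro-3,7-dimethoxy-2H-chromen-4-yl]oxy}(tert-butyl)dimethylsilane F7. DDQ with 2,4,6-collidine in CH2Cl2 at room temperature then abstracts the C2 hydride, which is activated by O1 and the donor aryl group, and loss of the silyl group gives 19.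

**Step 7.** The electron-rich aldehyde is a poor electrophile, so the condensation may stall, with self-condensation and saponification of the methoxyacetate consuming the base. The fallback is a Horner–Wadsworth–Emmons olefination. It sets out from aldehyde 12 and returns at ester 14. Methyl 2-(dimethoxyphosphoryl)-2-methoxyacetate F8 with NaH in THF (0 °C → rt) should give 14. A minor geometric isomer, methyl (E)-3-[5-(benzyloxy)-2,4-dimethoxyphenyl]-2-methoxyacrylate F9, may form and would be removed by chromatography. Ester 14 is then saponified as in the second stage of step 7.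

**Step 3.** The p-alkoxyphenol may be oxidised toward a quinone instead of being brominated, or over-brominated. The fallback introduces silicon by directed ortho-metallation and needs no halogenation. It sets out from phenol 4 and returns at silyl triflate 8.
- Isopropyl isocyanate with catalytic Et3N in CH2Cl2 gives 3-(benzyloxy)-2-chloro-4-methoxyphenyl N-isopropylcarbamate F10.
- TMSOTf and TMEDA in Et2O silylate the nitrogen in situ, giving 3-(benzyloxy)-2-chloro-4-methoxyphenyl N-isopropyl-N-(trimethylsilyl)carbamate F11.
- n-BuLi and TMEDA at −78 °C lithiate the only free position ortho to the carbamate, and TMSCl gives 3-(benzyloxy)-2-chloro-4-methoxy-6-(trimethylsilyl)phenyl N-isopropyl-N-(trimethylsilyl)carbamate F12.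
- Acidic work-up gives 3-(benzyloxy)-2-chloro-4-methoxy-6-(trimethylsilyl)phenyl N-isopropylcarbamate F13.
- DBU and Et2NH in MeCN at 40 °C cleave the carbamate, and PhNTf2 added to the same pot triflates the liberated phenoxide (the anion present in 7) to give 8.

This fallback costs one more step than steps 3 and 4, and its own risk is competing benzylic lithiation of the benzyl ether.

## Further compounds

F1 | step 8 | 4-(benzyloxy)-3-methoxyphenol | COc1cc(O)ccc1OCc1ccccc1
F2 | step 8 | 4-(benzyloxy)-2-iodo-5-methoxyphenol | COc1cc(O)c(I)cc1OCc1ccccc1
F3 | step 8 | 4-(benzyloxy)-2-iodo-5-methoxyphenyl (Z)-3-[5-(benzyloxy)-2,4-dimethoxyphenyl]-2-methoxyacrylate | CO/C(C(=O)Oc1cc(OC)c(OCc2ccccc2)cc1I)=C\c1cc(OCc2ccccc2)c(OC)cc1OC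
F4 | step 8 | (±)-trans-6-(benzyloxy)-2-[5-(benzyloxy)-2,4-dimethoxyphenyl]-3,7-dimethoxychroman-4-one (2R,3R enantiomer drawn) | COc1cc(OC)c(OCc2ccccc2)cc1[C@@H]1[C@H](C(=O)c2cc(OCc3ccccc3)c(OC)cc2O1)OC
F5 | step 8 | 6-(benzyloxy)-2-[5-(benzyloxy)-2,4-dimethoxyphenyl]-3,7-dimethoxy-4H-chromen-4-one | COc1cc(OC)c(OCc2ccccc2)cc1-c1oc2cc(OC)c(OCc3ccccc3)cc2c(=O)c1OC
F6 | step 10 | 6-(benzyloxy)-2-[5-(benzyloxy)-2,4-dimethoxyphenyl]-3,7-dimethoxy-4H-chromen-4-one | COc1cc(OC)c(OCc2ccccc2)cc1-c1oc2cc(OC)c(OCc3ccccc3)cc2c(=O)c1OC
F7 | step 9 | (±)-{[6-(benzyloxy)-2-[5-(benzyloxy)-2,4-dimethoxyphenyl]-5-chloro-3,7-dimethoxy-2H-chromen-4-yl]oxy}(tert-butyl)dimethylsilane (one enantiomer drawn) | COc1cc(OC)c(OCc2ccccc2)cc1[C@@H]1Oc2cc(OC)c(OCc3ccccc3)c(Cl)c2C(O[Si](C)(C)C(C)(C)C)=C1OC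
F8 | step 7 | methyl 2-(dimethoxyphosphoryl)-2-methoxyacetate | COC(C(=O)OC)P(=O)(OC)OC
F9 | step 7 | methyl (E)-3-[5-(benzyloxy)-2,4-dimethoxyphenyl]-2-methoxyacrylate | CO/C(C(=O)OC)=C/c1cc(OCc2ccccc2)c(OC)cc1OC
F10 | step 3 | 3-(benzyloxy)-2-chloro-4-methoxyphenyl N-isopropylcarbamate | COc1ccc(OC(=O)NC(C)C)c(Cl)c1OCc1ccccc1
F11 | step 3 | 3-(benzyloxy)-2-chloro-4-methoxyphenyl N-isopropyl-N-(trimethylsilyl)carbamate | COc1ccc(OC(=O)N(C(C)C)[Si](C)(C)C)c(Cl)c1OCc1ccccc1
F12 | step 3 | 3-(benzyloxy)-2-chloro-4-methoxy-6-(trimethylsilyl)phenyl N-isopropyl-N-(trimethylsilyl)carbamate | COc1cc([Si](C)(C)C)c(OC(=O)N(C(C)C)[Si](C)(C)C)c(Cl)c1OCc1ccccc1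
F13 | step 3 | 3-(benzyloxy)-2-chloro-4-methoxy-6-(trimethylsilyl)phenyl N-isopropylcarbamate | COc1cc([Si](C)(C)C)c(OC(=O)NC(C)C)c(Cl)c1OCc1ccccc1
A1 | alternative 1 | (±)-1-[2,5-bis(benzyloxy)-4-methoxyphenyl]-3-[5-(benzyloxy)-2,4-dimethoxyphenyl]-2-methoxypropane-1,3-dione (enolisable centre drawn as one enantiomer) | CO[C@H](C(=O)c1cc(OCc2ccccc2)c(OC)cc1OCc1ccccc1)C(=O)c1cc(OCc2ccccc2)c(OC)cc1OC
A2 | alternative 1 | 1,4-bis(benzyloxy)-2-iodo-5-methoxybenzene | COc1cc(OCc2ccccc2)c(I)cc1OCc1ccccc1
A3 | alternative 1 | 1-[5-(benzyloxy)-2,4-dimethoxyphenyl]-2-methoxyethan-1-one | COCC(=O)c1cc(OCc2ccccc2)c(OC)cc1OC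
A4 | alternative 2 | 2-[5-(benzyloxy)-2,4-dimethoxyphenyl]-6-hydroxy-3,7-dimethoxy-4H-chromen-4-one | COc1c(-c2cc(OCc3ccccc3)c(OC)cc2OC)oc2cc(OC)c(O)cc2c1=O
A5 | alternative 2 | 2-[5-(benzyloxy)-2,4-dimethoxyphenyl]-5-(2-diazoacetyl)-3-methoxy-6-[(E)-2-methoxyvinyl]-4H-pyran-4-one | CO/C=C/c1oc(-c2cc(OCc3ccccc3)c(OC)cc2OC)c(OC)c(=O)c1C(=O)C=[N+]=[N-]
A6 | alternative 3 | 6-(benzyloxy)-2-[5-(benzyloxy)-2,4-dimethoxyphenyl]-3,7-dimethoxy-4H-chromen-4-one | COc1cc(OC)c(-c2oc3cc(OC)c(OCc4ccccc4)cc3c(=O)c2OC)cc1OCc1ccccc1
A7 | alternative 3 | (±)-1-[5-(benzyloxy)-2-bromo-4-methoxyphenyl]-3-[5-(benzyloxy)-2,4-dimethoxyphenyl]-2-methoxypropane-1,3-dione (enolisable centre drawn as one enantiomer) | CO[C@H](C(=O)c1cc(OCc2ccccc2)c(OC)cc1Br)C(=O)c1cc(OCc2ccccc2)c(OC)cc1OC
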